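The minute is the unit to reckon in, so the seconds of the south-west run are read as fractions of a minute, and amounts are fractions of the X charge.

| flask | X | Q | remark | time |
|---|---|---|---|---|
| south | 0.50 mM | 0.56 mol% | run made earlier |  |
| south-west | 0.50 mM | 0.28 mol% | run made earlier |  |
| theta | 0.50 mM | 0.56 mol% | one stirred flow tank at steady state, fed with the mixture as stated, mean residence time 40.0 min |  |
| alpha | 0.50 mM | 0.56 mol% | one stirred flow tank at steady state, fed with the mixture as stated, mean residence time 4.0 min |  |
| epsilon | 0.50 mM (fed, over 3.20 min) | 0.56 mol% | a stirred flask in which X is dosed at a steady rate over 3.20 min without added volume, worked up at 4.0 min | 4.0 min |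
| beta | 0.50 mM | 0.56 mol% | a closed flask charged with all of it at once and left for 4.0 min | 4.0 min |

south run (percent of the X charged)

| time / min | D / % | X / % |
|---|---|---|
| 0.200 | 23.1 | 73.9 |
| 0.333 | 31.7 | 60.2 |
| 0.500 | 39.0 | 46.7 |
| 0.833 | 45.2 | 30.3 |
| 1.33 | 46.6 | 14.3 |
| 2.50 | 39.9 | 4.6 |

south-west run (percent of the X charged)

| time / s | D / % | X / % |
|---|---|---|
| 10.0 | 21.3 | 78.7 |
| 15.0 | 26.9 | 67.5 |
| 25.0 | 38.7 | 54.3 |
| 40.0 | 44.9 | 37.3 |
| 60.0 | 51.1 | 23.2 |
| 80.0 | 49.4 | 15.8 |

(standard deviation of a reading: 1 percentage point)

- the stated concentrations are those of everything mixed, before any reaction; amounts are the same in each set-up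
- steps that have been proposed: X <-> D; D + Q <-> E + Q; D <-> L
- the feed brings no volume worth counting
- the earlier runs were made in a closed, stirred flask

* the set-up with the highest amount of D at the outlet or at the end, in percent of the X put in ("none" if the first two lie within 2 percentage points) (theta / alpha / epsilon / beta / none)
* amount of D at the outlet or at the end, in percent of the X put in, theta
* amount of D at the outlet or at the end, in percent of the X put in, alpha
* amount of D at the outlet or at the end, in percent of the X put in, epsilon
* amount of D at the outlet or at the end, in percent of the X put in, beta

The south run looks contradictory: between 1.33 min and 2.50 min, X falls from 14.3% to 4.6%, yet D, which X feeds, also falls, from 46.6% to 39.9%. The balance clears this up, since X handed over 9.7 percentage points in that interval while X and D together lost 16 points, so D was drained faster than it was fed.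

The supply keeps time by the decade time of X, the time in which the X left falls by a power of ten, and the logarithms of the south readings between 0.200 min and 1.33 min give 1.58 min. The south-west run, at half the Q, gives about the same, 1.67 min, so the loading of Q leaves this clock in place within the scatter.

Q is a catalyst, which makes the step from D to E pseudo-first-order, and the other two proposed steps have one species on each side, so each dose of X ages on its own along the south curve. In flask epsilon at 4.0 min, the doses therefore span ages from 0.800 min to 4.0 min, or 0.505 to 2.53 decades. That window holds the highest south reading of D, at 0.842 decades, while flask beta sits wholly at the old end. The reckoning here therefore puts epsilon above beta, with X left at the average over the window, 6.67%.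

The forecast chose epsilon, with D at 33% in theta, 38% in alpha, 41% in epsilon and 37% in beta, on the ground that “All steps are first order”.

The flasks give 29.2% in theta, 35.3% in alpha, 40.8% in epsilon and 34.0% in beta, so epsilon leads, and X left in epsilon is 7.6% against the reckoned 6.67%.

    X ⇌ D (K = 27.0, k = 0.0250 /s)
    D + Q ⇌ E + Q, rate k2*[Q]*[D] forward; the back reaction follows from the equilibrium constant (K = 0.440, k = 5800 /M/s)
    D ⇌ L (K = 2.10, k = 0.00800 /s)

A neighbour of epsilon charged with 0.34 mol% of Q is reckoned with the same decade time, 1.58 min, and the same window, so the same reckoning again gives 6.67% of X. That neighbour holds 7.7% of X at the end, and its D stands at 40.9%.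

The numbers in the tables were computed for substances that don't exist; scatter was added.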